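**Plan** (guaiane numbering: C1 = sp2 ring-fusion carbon, C2, C3, C4 = C(Me)OH, C5 = ring-fusion CH, C6 = CHOH, C7 = CH-iPr, C8 = CH-O-ester, C9 = CH2, C10 = C(Me)=)
- Retrosynthesis: cut the C8–O ester bond (made with inversion), re-form a temporary ether bridge C1–O–C8 (alkene moves from C1=C10 to C9=C10), then cut C1–C5 and C7–C8 together, then the isobutyl–C6 bond and the C3–C4 bond.
- Enabling feature: C6 (oxygenated) flanked by C5 and C7 is a 2-oxyallyl unit; the C4 oxygen next to C5 is the oxygen of a C4–C5 epoxide that releases it; C1, C10(Me), C9, C8 plus the C8 oxygen are a 2-alkyl-3-methylfuran; the C2–C3–C4 tether makes the C1–C5 bond close the cyclopentane while both bonds close the seven-membered ring.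
- Forward: furan side chain by B-alkyl Suzuki coupling, asymmetric epoxidation, epoxy ketone, enol silane, intramolecular (4+3) cycloaddition (both carbocycles at once), C6 reduction, reductive opening of the bridge (sets C1=C10), inverting esterification, desilylation.
- Stereochemistry: C4 from the Sharpless epoxidation (only external source); C5 by inversion at the epoxide carbon; C7 from the Z enol silane; C6 by hydride attack on the open face of the bicyclic ketone; C8 from the furan face, then inverted in the esterification.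

Key step: step 9

**Step 1**
Reactants: 1 3-methylfuran-2-carbaldehyde
Product: 2 2-ethenyl-3-methylfuran
Conditions: Ph3PCH3Br, KOtBu, THF, 0 °C → rt
Reagents that add atoms: methyltriphenylphosphonium bromide, C[P+](c1ccccc1)(c1ccccc1)c1ccccc1.[Br-]
Why: Wittig methylenation of an aromatic aldehyde with the non-stabilised ylide should be clean, and the volatile vinylfuran is carried on as a solution.

**Step 2**
Reactants: 3 but-2-yn-1-ol
Product: 5 (2Z)-3-iodobut-2-en-1-ol, via cyclic alkenylalanate 4 (not isolated)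
Conditions: NaAlH2(OCH2CH2OMe)2, Et2O, 0 °C → rt; then I2, THF, −78 °C
Reagents that add atoms: iodine, II
Why: alkoxide-directed trans-hydroalumination of the propargylic alcohol puts aluminium on C3 anti to the new C2–H, and iodinolysis with retention gives the Z iodide (iodine cis to CH2OH).

**Step 3**
Reactants: 2 2-ethenyl-3-methylfuran, 5 (2Z)-3-iodobut-2-en-1-ol
Product: 7 (2Z)-3-methyl-5-(3-methylfuran-2-yl)pent-2-en-1-ol, via B-alkyl-9-BBN borane 6 (not isolated)
Conditions: 9-BBN, THF, 0 °C → rt; then 5, Pd(dppf)Cl2 (5 mol%), AsPh3, Cs2CO3, DMF/H2O, rt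
Reagents that add atoms: none
Why: anti-Markovnikov hydroboration of the vinyl group followed by B-alkyl Suzuki–Miyaura coupling proceeds with retention at the alkenyl iodide, so the furylethyl chain ends cis to CH2OH (nerol-type Z alkene).

**Step 4**
Reactants: 7 (2Z)-3-methyl-5-(3-methylfuran-2-yl)pent-2-en-1-ol
Product: 8 [(2R,3S)-3-methyl-3-[2-(3-methylfuran-2-yl)ethyl]oxiran-2-yl]methanol
Conditions: Ti(OiPr)4 (10 mol%), D-(−)-diethyl tartrate (12 mol%), t-BuOOH, 4 Å MS, CH2Cl2, −20 °C
Reagents that add atoms: tert-butyl hydroperoxide, CC(C)(C)OO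
Why: Sharpless asymmetric epoxidation of a Z-trisubstituted allylic alcohol, where the D-tartrate complex should deliver oxygen to the face that gives the (2R,3S) epoxide (mirror image of the nerol/L-tartrate case), setting C4 (S) and, cis-fused to it, C5.

**Step 5**
Reactants: 8 [(2R,3S)-3-methyl-3-[2-(3-methylfuran-2-yl)ethyl]oxiran-2-yl]methanol
Product: 9 (2S,3S)-3-methyl-3-[2-(3-methylfuran-2-yl)ethyl]oxirane-2-carbaldehyde
Conditions: DMP (1,1,1-triacetoxy-1,2-benziodoxol-3-one), pyridine, CH2Cl2, 0 °C → rt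
Reagents that add atoms: none
Why: buffered periodinane oxidation of the primary alcohol leaves the epoxide and the furan untouched (the descriptor at the oxirane CH changes by priority only).

**Step 6**
Reactants: 9 (2S,3S)-3-methyl-3-[2-(3-methylfuran-2-yl)ethyl]oxirane-2-carbaldehyde, 10 isobutylmagnesium bromide
Product: 11 3-methyl-1-[(2R,3S)-3-methyl-3-[2-(3-methylfuran-2-yl)ethyl]oxiran-2-yl]butan-1-ol (both carbinol epimers)
Conditions: THF, −78 °C; aq. NH4Cl
Reagents that add atoms: none
Why: Grignard addition to the aldehyde is faster than epoxide opening at low temperature, and the new carbinol centre is removed in the next step.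

**Step 7**
Reactants: 11 3-methyl-1-[(2R,3S)-3-methyl-3-[2-(3-methylfuran-2-yl)ethyl]oxiran-2-yl]butan-1-ol
Product: 12 3-methyl-1-[(2S,3S)-3-methyl-3-[2-(3-methylfuran-2-yl)ethyl]oxiran-2-yl]butan-1-one
Conditions: DMP, pyridine, CH2Cl2, 0 °C → rt
Reagents that add atoms: none
Why: periodinane oxidation of the secondary alcohol gives the α,β-epoxy ketone without base, so the epoxide carbon next to the carbonyl is not epimerised.

**Step 8**
Reactants: 12 3-methyl-1-[(2S,3S)-3-methyl-3-[2-(3-methylfuran-2-yl)ethyl]oxiran-2-yl]butan-1-one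
Product: 13 triethyl({(1Z)-3-methyl-1-[(2S,3S)-3-methyl-3-[2-(3-methylfuran-2-yl)ethyl]oxiran-2-yl]but-1-en-1-yl}oxy)silane
Conditions: Et3SiOTf, Et3N (excess), CH2Cl2, −78 °C
Reagents that add atoms: triethylsilyl trifluoromethanesulfonate, CC[Si](CC)(CC)OS(=O)(=O)C(F)(F)F
Why: soft enolisation can only occur toward C7 (C5 is an epoxide carbon) and should give the Z enol silane (isopropyl cis to OSi, away from the oxirane), while the excess amine keeps the epoxide unactivated.

**Step 9**
Reactants: 13 triethyl({(1Z)-3-methyl-1-[(2S,3S)-3-methyl-3-[2-(3-methylfuran-2-yl)ethyl]oxiran-2-yl]but-1-en-1-yl}oxy)silane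
Product: 14 (1R,4S,5R,7R,8R)-1,8-epoxy-4-(triethylsilyloxy)guai-9-en-6-one
Conditions: Et3SiOTf (10 mol%), CH2Cl2, −78 °C; Et3N quench
Reagents that add atoms: none
Why: Et3SiOTf silylates the epoxide oxygen, and as the C5–O bond breaks with help from the enol silane π-bond (a 2-silyloxyallyl cation C5–C6–C7 in the making) the furan α-carbon C1 attacks C5 from the rear and C7 closes on the other furan α-carbon C8, after which the silyl group leaves the C6 oxocarbenium and carries the chain. The closest known reaction type is the silyl triflate-catalysed intramolecular (4+3) cycloaddition of epoxy enol silanes with tethered furans, a variant of the oxyallyl cation–furan (4+3) cycloaddition. The cyclopentane closes by 5-exo attack of C1 on the epoxide carbon through the C2–C3–C4 tether, and the seven-membered ring closes when the C7–C8 bond completes the 2,5-addition across the furan (7-endo closure of the enol silane carbon on the furan-derived oxocarbenium), giving an 8-oxabicyclo[3.2.1]octenone. C5 is set by inversion at the epoxide carbon (stereospecific, so its relation to C4 follows from the Z epoxide and the enantiomeric purity of 8 should be carried over), C7 by the Z enol silane geometry in the W-shaped allyl unit, and C1 and C8 by suprafacial addition to the furan in the extended orientation. The step needs C5–O and not C4–O cleavage, secured because only ionisation at C5 is conjugated with the enol silane, and it needs the extended and not the compact approach, secured because the extended mode puts the small furan oxygen and not the C10 methyl next to the quaternary C4 and fuses the cyclopentane through the less strained pseudo-axial bond. The bridge is then cis to the C4–C5 bond and to the isopropyl group, C1 is a temporary centre, and C8 is corrected in step 14.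

**Step 10**
Reactants: 14 (1R,4S,5R,7R,8R)-1,8-epoxy-4-(triethylsilyloxy)guai-9-en-6-one
Product: 15 (1R,4S,5R,6R,7S,8R)-1,8-epoxy-4-(triethylsilyloxy)guai-9-en-6-ol
Conditions: NaBH4, CeCl3·7H2O, MeOH, −40 °C
Reagents that add atoms: none
Why: in 14 both α-substituents lie on the bridge side, so the pyranone ring should sit as a boat and hydride (Luche reduction) should enter from the open outer face, placing the C6 hydroxyl cis to the bridge, to C4 and to the isopropyl group, while the non-basic medium avoids epimerisation at C7.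

**Step 11**
Reactants: 15 (1R,4S,5R,6R,7S,8R)-1,8-epoxy-4-(triethylsilyloxy)guai-9-en-6-ol
Product: 16 (1R,4S,5R,6R,7R,8R)-1,8-epoxy-4,6-bis(triethylsilyloxy)guai-9-ene
Conditions: Et3SiOTf, 2,6-lutidine, CH2Cl2, −78 → 0 °C
Reagents that add atoms: triethylsilyl trifluoromethanesulfonate, CC[Si](CC)(CC)OS(=O)(=O)C(F)(F)F
Why: silyl triflate silylation of the hindered secondary alcohol keeps the C6 oxygen from capturing the allyl cation in step 12 and from competing in step 14.

**Step 12**
Reactants: 16 (1R,4S,5R,6R,7R,8R)-1,8-epoxy-4,6-bis(triethylsilyloxy)guai-9-ene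
Product: 17 (4S,5S,6R,7R,8R)-4,6-bis(triethylsilyloxy)guai-1(10)-en-8-ol
Conditions: Et3SiH (5 equiv), BF3·OEt2 (1.5 equiv), CH2Cl2, −78 → −40 °C; aq. NaHCO3
Reagents that add atoms: none
Why: ionic hydrogenation, in which BF3 binds the bridging oxygen, the tertiary allylic C1–O bond ionises to the C1–C10–C9 allyl cation, and Et3SiH delivers hydride to the less hindered secondary terminus C9, giving the tetrasubstituted C1=C10 alkene and freeing the C8 hydroxyl with its configuration untouched.

**Step 13**
Reactants: 18 4-hydroxybenzoic acid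
Product: 20 4-(tert-butyldimethylsilyloxy)benzoic acid, via bis-silylated acid 19 (not isolated)
Conditions: TBSCl (2.2 equiv), imidazole, DMF, rt; then AcOH/THF/H2O, rt
Reagents that add atoms: tert-butyldimethylsilyl chloride, CC(C)(C)[Si](C)(C)Cl
Why: exhaustive silylation followed by mild aqueous acid hydrolyses the labile silyl ester and leaves the aryl silyl ether.

**Step 14**
Reactants: 17 (4S,5S,6R,7R,8R)-4,6-bis(triethylsilyloxy)guai-1(10)-en-8-ol, 20 4-(tert-butyldimethylsilyloxy)benzoic acid
Product: 21 (4S,5S,6R,7R,8S)-4,6-bis(triethylsilyloxy)guai-1(10)-en-8-yl 4-(tert-butyldimethylsilyloxy)benzoate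
Conditions: PPh3, DIAD, toluene/THF, 0 °C → rt
Reagents that add atoms: none
Why: Mitsunobu esterification, in which the carboxylate displaces the C8 alkoxyphosphonium from the opposite face (the face free of the isopropyl and C6 silyloxy groups), inverting C8 to the configuration of the target.

**Step 15**
Reactants: 21 (4S,5S,6R,7R,8S)-4,6-bis(triethylsilyloxy)guai-1(10)-en-8-yl 4-(tert-butyldimethylsilyloxy)benzoate
Product: 22 (4S,5S,6R,7S,8S)-4,6-dihydroxyguai-1(10)-en-8-yl 4-hydroxybenzoate
Conditions: HF·pyridine, pyridine, THF, 0 °C → rt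
Reagents that add atoms: none
Why: buffered fluoride cleavage of the two triethylsilyl ethers and the aryl silyl ether should leave the ester, the tertiary alcohol and the tetrasubstituted alkene intact and touches no stereocentre.

**Compound list**
1 | 3-methylfuran-2-carbaldehyde | O=Cc1occc1C | starting material
2 | 2-ethenyl-3-methylfuran | C=Cc1occc1C | intermediate
3 | but-2-yn-1-ol | CC#CCO | starting material
4 | sodium 2,2-bis(2-methoxyethoxy)-3-methyl-2,5-dihydro-1,2-oxaaluminol-2-uide (cyclic alkenylalanate) | [Na+].CC1=CCO[Al-]1(OCCOC)OCCOC | intermediate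
5 | (2Z)-3-iodobut-2-en-1-ol | C/C(I)=C/CO | intermediate
6 | 9-[2-(3-methylfuran-2-yl)ethyl]-9-borabicyclo[3.3.1]nonane | Cc1ccoc1CCB1C2CCCC1CCC2 | intermediate
7 | (2Z)-3-methyl-5-(3-methylfuran-2-yl)pent-2-en-1-ol | C/C(CCc1occc1C)=C/CO | intermediate
8 | [(2R,3S)-3-methyl-3-[2-(3-methylfuran-2-yl)ethyl]oxiran-2-yl]methanol | OC[C@H]1O[C@@]1(C)CCc1occc1C | intermediate
9 | (2S,3S)-3-methyl-3-[2-(3-methylfuran-2-yl)ethyl]oxirane-2-carbaldehyde | O=C[C@H]1O[C@@]1(C)CCc1occc1C | intermediate
10 | isobutylmagnesium bromide | CC(C)C[Mg]Br | starting material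
11 | 3-methyl-1-[(2R,3S)-3-methyl-3-[2-(3-methylfuran-2-yl)ethyl]oxiran-2-yl]butan-1-ol (carbinol epimers) | CC(C)CC(O)[C@H]1O[C@@]1(C)CCc1occc1C | intermediate
12 | 3-methyl-1-[(2S,3S)-3-methyl-3-[2-(3-methylfuran-2-yl)ethyl]oxiran-2-yl]butan-1-one | CC(C)CC(=O)[C@H]1O[C@@]1(C)CCc1occc1C | intermediate
13 | triethyl({(1Z)-3-methyl-1-[(2S,3S)-3-methyl-3-[2-(3-methylfuran-2-yl)ethyl]oxiran-2-yl]but-1-en-1-yl}oxy)silane | CC(C)/C=C(/[C@H]1O[C@@]1(C)CCc1occc1C)O[Si](CC)(CC)CC | intermediate
14 | (1R,4S,5R,7R,8R)-1,8-epoxy-4-(triethylsilyloxy)guai-9-en-6-one (oxygen bridge C1–O–C8 cis to the C4–C5 bond and to the isopropyl group) | CC1=C[C@@H]2[C@@H](C(C)C)C(=O)[C@H]3[C@@](C)(O[Si](CC)(CC)CC)CC[C@]13O2 | intermediate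
15 | (1R,4S,5R,6R,7S,8R)-1,8-epoxy-4-(triethylsilyloxy)guai-9-en-6-ol (C6 hydroxyl cis to the bridge) | CC1=C[C@@H]2[C@@H](C(C)C)[C@@H](O)[C@H]3[C@@](C)(O[Si](CC)(CC)CC)CC[C@]13O2 | intermediate
16 | (1R,4S,5R,6R,7R,8R)-1,8-epoxy-4,6-bis(triethylsilyloxy)guai-9-ene | CC1=C[C@@H]2[C@@H](C(C)C)[C@@H](O[Si](CC)(CC)CC)[C@H]3[C@@](C)(O[Si](CC)(CC)CC)CC[C@]13O2 | intermediate
17 | (4S,5S,6R,7R,8R)-4,6-bis(triethylsilyloxy)guai-1(10)-en-8-ol (C8 hydroxyl cis to the isopropyl group) | CC1=C2CC[C@](C)(O[Si](CC)(CC)CC)[C@@H]2[C@H](O[Si](CC)(CC)CC)[C@H](C(C)C)[C@H](O)C1 | intermediate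
18 | 4-hydroxybenzoic acid | OC(=O)c1ccc(O)cc1 | starting material
19 | tert-butyldimethylsilyl 4-(tert-butyldimethylsilyloxy)benzoate | CC(C)(C)[Si](C)(C)OC(=O)c1ccc(O[Si](C)(C)C(C)(C)C)cc1 | intermediate
20 | 4-(tert-butyldimethylsilyloxy)benzoic acid | OC(=O)c1ccc(O[Si](C)(C)C(C)(C)C)cc1 | intermediate
21 | (4S,5S,6R,7R,8S)-4,6-bis(triethylsilyloxy)guai-1(10)-en-8-yl 4-(tert-butyldimethylsilyloxy)benzoate | CC1=C2CC[C@](C)(O[Si](CC)(CC)CC)[C@@H]2[C@H](O[Si](CC)(CC)CC)[C@H](C(C)C)[C@@H](OC(=O)c2ccc(O[Si](C)(C)C(C)(C)C)cc2)C1 | intermediate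
22 | (4S,5S,6R,7S,8S)-4,6-dihydroxyguai-1(10)-en-8-yl 4-hydroxybenzoate, i.e. (3S,3aS,4R,5S,6S)-3,4-dihydroxy-3,8-dimethyl-5-(propan-2-yl)-1,2,3,3a,4,5,6,7-octahydroazulen-6-yl 4-hydroxybenzoate | CC1=C2CC[C@](C)(O)[C@@H]2[C@H](O)[C@H](C(C)C)[C@@H](OC(=O)c2ccc(O)cc2)C1 | target

**Totals:** 15 steps; longest linear sequence 13 steps (steps 1, 3–12, 14, 15).

**Steps most likely to fail**

1. Step 9. The furan may add in the compact instead of the extended orientation (poor facial selectivity across the furan), which would place the oxygen bridge trans to C4 and to the isopropyl group. The fallback sets out from 13 and uses that adduct without inversion at C8. The compact-mode ketone (1S,4S,5R,7R,8S)-1,8-epoxy-4-(triethylsilyloxy)guai-9-en-6-one F1, a chair bicycle with both α-substituents equatorial, is reduced from the bridge face with LiBH(s-Bu)3 (THF, −78 °C) to the axial alcohol (1S,4S,5R,6R,7S,8S)-1,8-epoxy-4-(triethylsilyloxy)guai-9-en-6-ol F2. Silylation (Et3SiOTf, 2,6-lutidine) gives the bis-silyl ether F3, and Et3SiH/BF3·OEt2 as in step 12 gives (4S,5S,6R,7R,8S)-4,6-bis(triethylsilyloxy)guai-1(10)-en-8-ol F4, whose C8 hydroxyl already has the target configuration. F4 is acylated with 20 with retention by Yamaguchi esterification (2,4,6-trichlorobenzoyl chloride, Et3N, DMAP, toluene), and the route is rejoined at 21.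

2. Step 12. The allyl cation may lose a proton to give a diene, be captured by the C6 oxygen, or ionisation may occur at the secondary C8–O bond instead of the tertiary C1–O bond. The fallback sets out from 16 and separates ether cleavage from reduction. Me2BBr (CH2Cl2, −78 °C) opens the bridge to the allylic bromide 9-bromo-4,6-bis(triethylsilyloxy)guai-1(10)-en-8-ol F5. Radical chain reduction (Bu3SnH, AIBN, benzene, 80 °C) then removes bromine, the allyl radical taking hydrogen at the less hindered C9, and the route is rejoined at 17.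

3. Step 14. The activated C8 oxygen may be lost by elimination toward C9 or C7, or the hindered alcohol may fail to be activated. The fallback sets out from 17 and uses a preformed leaving group. MsCl, Et3N and DMAP (CH2Cl2, 0 °C) give the 8-O-methanesulfonate F6. Displacement with caesium 4-(tert-butyldimethylsilyloxy)benzoate F7 (made from 20 and Cs2CO3) and 18-crown-6 in toluene at 80–100 °C proceeds by SN2 with inversion, and the route is rejoined at 21.

**Further compounds**
F1 | step 9 | (1S,4S,5R,7R,8S)-1,8-epoxy-4-(triethylsilyloxy)guai-9-en-6-one (bridge trans to C4 and isopropyl) | CC1=C[C@H]2[C@@H](C(C)C)C(=O)[C@H]3[C@@](C)(O[Si](CC)(CC)CC)CC[C@@]13O2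
F2 | step 9 | (1S,4S,5R,6R,7S,8S)-1,8-epoxy-4-(triethylsilyloxy)guai-9-en-6-ol | CC1=C[C@H]2[C@@H](C(C)C)[C@@H](O)[C@H]3[C@@](C)(O[Si](CC)(CC)CC)CC[C@@]13O2
F3 | step 9 | (1S,4S,5R,6R,7R,8S)-1,8-epoxy-4,6-bis(triethylsilyloxy)guai-9-ene | CC1=C[C@H]2[C@@H](C(C)C)[C@@H](O[Si](CC)(CC)CC)[C@H]3[C@@](C)(O[Si](CC)(CC)CC)CC[C@@]13O2
F4 | step 9 | (4S,5S,6R,7R,8S)-4,6-bis(triethylsilyloxy)guai-1(10)-en-8-ol | CC1=C2CC[C@](C)(O[Si](CC)(CC)CC)[C@@H]2[C@H](O[Si](CC)(CC)CC)[C@H](C(C)C)[C@@H](O)C1
F5 | step 12 | 9-bromo-4,6-bis(triethylsilyloxy)guai-1(10)-en-8-ol (C9 epimers, other centres as in 17) | CC1=C2CC[C@](C)(O[Si](CC)(CC)CC)[C@@H]2[C@H](O[Si](CC)(CC)CC)[C@H](C(C)C)[C@H](O)C1Br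
F6 | step 14 | 4,6-bis(triethylsilyloxy)guai-1(10)-en-8-yl methanesulfonate (configuration as in 17) | CC1=C2CC[C@](C)(O[Si](CC)(CC)CC)[C@@H]2[C@H](O[Si](CC)(CC)CC)[C@H](C(C)C)[C@H](OS(C)(=O)=O)C1
F7 | step 14 | caesium 4-(tert-butyldimethylsilyloxy)benzoate | [Cs+].[O-]C(=O)c1ccc(O[Si](C)(C)C(C)(C)C)cc1
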